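**Retrosynthetic overview**

1. Numbering and feature: the 14-membered carbocycle is C1–C14 (E-alkenes C3=C4, C7=C8, C11=C12; C6–OH; C10–OAc), trans-fused at C1/C2 to the γ-lactone O–C16(=O)–C15(=C17). Its only saturated two-carbon bridge, C13–C14, links the fusion stereocentre C1 to the E-trisubstituted alkene C11=C12, so the sp2–sp3 bond C12–C13 is the ring-closing bond.
2. Endgame: after ring closure, C15 is methylenated, the C10 silyl ether is exchanged for the acetate and the C6 silyl ether is removed; the exo-methylene is withheld until after the hydroboration.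
3. Key disconnection: C12–C13, by intramolecular B-alkyl Suzuki–Miyaura coupling of the 9-BBN adduct of a C1 vinyl group (C14=C13) with an (E)-C12 alkenyl iodide in a seco trans-4-vinyl-5-alkenyl-γ-butyrolactone.
4. Seco lactone: anti vinyl-cuprate addition to a butenolide sets C1; asymmetric propiolate addition to the C2 enal sets C2 and Z-semihydrogenation closes the lactone; two rounds of catalytic asymmetric vinylogous Mukaiyama aldol set C10 and C6 and build both E C(Me)=CH units, starting from (E)-3-iodobut-2-enal, whose iodide is installed first from but-2-yn-1-ol.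
5. Ring order: γ-lactone first (step 13), 14-membered carbocycle second (step 15).

Key step: step 15

Assumption: the facial sense of the three catalyst-controlled additions is taken from the accepted models ((S,S)-bisphosphoramide·SiCl4 sends the dienolate to the aldehyde Si face; (R,R)-ProPhenol·Zn sends the acetylide to the Re face); if a model proves reversed for these enals, the antipodal ligand is used and nothing else changes.

**Route**

Step 1
Reactants: 1 but-2-yn-1-ol
Product: 3 (E)-3-iodobut-2-en-1-ol, via alkenylzirconocene 2 (not isolated)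
Conditions: Cp2Zr(H)Cl (2.3 equiv), THF, 0 °C → rt; then I2 (1.1 equiv), THF, 0 °C
Reagents that add atoms: molecular iodine, II
Why: Hydrozirconation–iodination: after O-zirconation, syn H–Zr addition equilibrates to the regioisomer with zirconium on the methyl-bearing carbon remote from the CH2O–Zr group, and iodinolysis of the C–Zr bond with retention gives the E iodide (methyl cis to CH2OH); it is done first because later esters, enals, the lactone and the vinyl group would not tolerate the zirconium hydride.

Step 2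
Reactants: 3 (E)-3-iodobut-2-en-1-ol
Product: 4 (E)-3-iodobut-2-enal
Conditions: activated MnO2 (excess), CH2Cl2, rt; used as a solution
Reagents that add atoms: none
Why: Allylic oxidation with MnO2 is selective for the allylic alcohol and should not isomerise or cleave the iodoalkene.

Step 3
Reactants: 5 methyl 3-methylbut-2-enoate
Product: 6 tert-butyl{[(1Z)-1-methoxy-3-methylbuta-1,3-dien-1-yl]oxy}dimethylsilane
Conditions: LDA, THF, −78 °C; then TBSCl, DMPU, −78 °C → rt
Reagents that add atoms: tert-butyldimethylsilyl chloride, CC(C)(C)[Si](C)(C)Cl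
Why: Kinetic γ-deprotonation of the senecioate and O-silylation of the extended enolate give the silyl dienol ether, the standard donor for vinylogous Mukaiyama aldol reactions (its C1=C2 geometry is inconsequential).

Step 4
Reactants: 4 (E)-3-iodobut-2-enal; 6 silyl dienol ether
Product: 7 methyl (2E,5S,6E)-5-hydroxy-7-iodo-3-methylocta-2,6-dienoate
Conditions: SiCl4 (1.1 equiv), (S,S)-binaphthyldiamine-derived bisphosphoramide (5 mol %), CH2Cl2, −78 °C; aq NaHCO3
Reagents that add atoms: none
Why: Catalytic enantioselective vinylogous Mukaiyama aldol: the chiral phosphoramide-bound trichlorosilyl cation activates the conjugated aldehyde and the dienolate attacks through its γ-carbon on the Si face, setting C10 as S under catalyst control and giving the E enoate through an open transition state.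

Step 5
Reactants: 7 hydroxy dienoate
Product: 8 methyl (2E,5S,6E)-7-iodo-3-methyl-5-(triethylsilyloxy)octa-2,6-dienoate
Conditions: TESCl, imidazole, CH2Cl2, 0 °C
Reagents that add atoms: chlorotriethylsilane, CC[Si](Cl)(CC)CC
Why: Standard silylation of the secondary allylic alcohol; TES is chosen because it must later be cleaved in the presence of a TBS ether.

Step 6
Reactants: 8 TES-protected dienoate
Product: 9 (2E,5S,6E)-7-iodo-3-methyl-5-(triethylsilyloxy)octa-2,6-dien-1-ol
Conditions: DIBAL-H (2.3 equiv), CH2Cl2, −78 °C; Rochelle salt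
Reagents that add atoms: none
Why: DIBAL-H 1,2-reduction of the conjugated ester to the allylic alcohol at low temperature leaves the alkenyl iodide and the silyl ether untouched.

Step 7
Reactants: 9 allylic alcohol
Product: 10 (2E,5S,6E)-7-iodo-3-methyl-5-(triethylsilyloxy)octa-2,6-dienal
Conditions: activated MnO2 (excess), CH2Cl2, rt
Reagents that add atoms: none
Why: Chemoselective allylic oxidation with MnO2 gives the E enal without touching the silyl ether or the iodide.

Step 8
Reactants: 10 dienal; 6 silyl dienol ether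
Product: 11 methyl (2E,5S,6E,9S,10E)-5-hydroxy-11-iodo-3,7-dimethyl-9-(triethylsilyloxy)dodeca-2,6,10-trienoate
Conditions: SiCl4 (1.1 equiv), (S,S)-bisphosphoramide (5 mol %), CH2Cl2, −78 °C; aq NaHCO3
Reagents that add atoms: none
Why: Second vinylogous Mukaiyama aldol: the same catalyst again directs γ-attack on the Si face of the conjugated aldehyde and sets C6 as S under catalyst control (the C10 centre is remote from the carbonyl), with the E enoate formed as before.

Step 9
Reactants: 11 hydroxy trienoate
Product: 12 methyl (2E,5S,6E,9S,10E)-5-(tert-butyldimethylsilyloxy)-11-iodo-3,7-dimethyl-9-(triethylsilyloxy)dodeca-2,6,10-trienoate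
Conditions: TBSCl, imidazole, DMAP (cat.), DMF, rt
Reagents that add atoms: tert-butyldimethylsilyl chloride, CC(C)(C)[Si](C)(C)Cl
Why: Standard silylation of the secondary allylic alcohol; TBS is chosen to outlast the C10 TES ether in the endgame.

Step 10
Reactants: 12 bis-silyl trienoate
Product: 13 (2E,5S,6E,9S,10E)-5-(tert-butyldimethylsilyloxy)-11-iodo-3,7-dimethyl-9-(triethylsilyloxy)dodeca-2,6,10-trien-1-ol
Conditions: DIBAL-H (2.3 equiv), CH2Cl2, −78 °C; Rochelle salt
Reagents that add atoms: none
Why: DIBAL-H 1,2-reduction of the enoate, as in step 6.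

Step 11
Reactants: 13 allylic alcohol
Product: 14 (2E,5S,6E,9S,10E)-5-(tert-butyldimethylsilyloxy)-11-iodo-3,7-dimethyl-9-(triethylsilyloxy)dodeca-2,6,10-trienal
Conditions: activated MnO2 (excess), CH2Cl2, rt
Reagents that add atoms: none
Why: Allylic oxidation with MnO2, as in step 7, gives the C2 enal.

Step 12
Reactants: 14 trienal; 15 ethyl propiolate
Product: 16 ethyl (4S,5E,8S,9E,12S,13E)-8-(tert-butyldimethylsilyloxy)-4-hydroxy-14-iodo-6,10-dimethyl-12-(triethylsilyloxy)pentadeca-5,9,13-trien-2-ynoate
Conditions: (R,R)-ProPhenol (20 mol %), Me2Zn (3 equiv), 15 (3 equiv), toluene, 0–4 °C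
Reagents that add atoms: none
Why: Zinc–ProPhenol catalysed asymmetric alkynylation: the dinuclear zinc complex delivers the zinc acetylide of the propiolate to the Re face of the enal and sets C2 as the (S)-propargylic carbinol; enals are a favoured substrate class, and dimethylzinc leaves the alkenyl iodide and silyl ethers alone.

Step 13
Reactants: 16 hydroxy ynoate
Product: 18 (5R)-5-[(1E,4S,5E,8S,9E)-4-(tert-butyldimethylsilyloxy)-10-iodo-2,6-dimethyl-8-(triethylsilyloxy)undeca-1,5,9-trien-1-yl]furan-2(5H)-one, via Z-hydroxy enoate 17 (not isolated)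
Conditions: H2 (1 atm), Lindlar catalyst, quinoline, EtOAc, rt, stopped after 1 equiv H2; then PPTS (cat.), CH2Cl2, rt
Reagents that add atoms: none
Why: Lindlar semihydrogenation (syn addition of H2) gives the Z γ-hydroxy enoate, whose cis geometry leads to lactonisation with loss of ethanol; the electron-poor ynoate should be reduced well before the hindered trisubstituted alkenyl iodide or the trisubstituted alkenes are attacked on the poisoned catalyst.

Step 14
Reactants: 18 butenolide; 19 vinylmagnesium bromide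
Product: 21 (4S,5R)-5-[(1E,4S,5E,8S,9E)-4-(tert-butyldimethylsilyloxy)-10-iodo-2,6-dimethyl-8-(triethylsilyloxy)undeca-1,5,9-trien-1-yl]-4-vinyldihydrofuran-2(3H)-one (seco lactone; 4,5-trans), via silyl ketene acetal 20 (not isolated)
Conditions: 19 (4 equiv), CuBr·SMe2 (2 equiv), TMSCl (4 equiv), THF, −78 °C; aq NH4Cl
Reagents that add atoms: none
Why: TMSCl-accelerated conjugate addition of the magnesium divinylcuprate to the butenolide takes place anti to the C2 alkenyl substituent (1,2-induction in the five-membered ring) and sets C1 trans to C2, the silyl ketene acetal being hydrolysed on work-up; at −78 °C the hindered alkenyl iodide should not undergo copper–iodine exchange.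

Step 15
Reactants: 21 seco lactone
Product: 23 (3aR,6E,8S,10E,12S,14E,15aR)-12-(tert-butyldimethylsilyloxy)-6,10,14-trimethyl-8-(triethylsilyloxy)-3a,4,5,8,9,12,13,15a-octahydrocyclotetradeca[b]furan-2(3H)-one (closed macrolactone), via B-alkyl-9-BBN borane 22 (not isolated)
Conditions: 9-BBN (2 equiv), THF, 0 °C → rt; then H2O; slow addition (12 h) to PdCl2(dppf)·CH2Cl2 (20 mol %), AsPh3 (40 mol %), Cs2CO3, DMF/THF/H2O, rt, about 1 mM
Reagents that add atoms: none
Why: 9-BBN adds anti-Markovnikov to the only monosubstituted alkene and puts boron on C13 (borane 22); after oxidative addition of Pd(0) into the C12–I bond with retention, the base-activated borate transfers its primary alkyl group to palladium and reductive elimination forms C12–C13. The closest known reaction type is the intramolecular B-alkyl Suzuki–Miyaura coupling used to close medium and large carbocycles and macrolides from ω-alkenyl alkenyl iodides. The 14-membered carbocycle is closed end-to-end (C13 onto C12) through a large-ring alkyl(alkenyl)palladium intermediate, while the γ-lactone is already in place and is not touched. No stereocentre is created: C1, C2, C6 and C10 are spectators, and the E geometry of C11=C12 is fixed in the iodide and carried through with retention. Three selectivities are needed: hydroboration of the vinyl group only (secured by the bulk of 9-BBN against the three trisubstituted alkenes and by the absence of the C15 exo-methylene), ring closure before oligomerisation (slow addition of 22 to the catalyst at high dilution), and C–I insertion before ionisation of the allylic lactone C2–O bond (the alkenyl iodide reacts far faster at room temperature and the allyl unit is trisubstituted). AsPh3 is added to speed transmetalation so that β-hydride elimination of the alkylpalladium and hydrolysis of the lactone by the aqueous carbonate stay behind.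

Step 16
Reactants: 23 closed macrolactone
Product: 24 (3S,3aR,6E,8S,10E,12S,14E,15aR)-3-[(dimethylamino)methyl]-12-(tert-butyldimethylsilyloxy)-6,10,14-trimethyl-8-(triethylsilyloxy)-3a,4,5,8,9,12,13,15a-octahydrocyclotetradeca[b]furan-2(3H)-one
Conditions: LDA (1.3 equiv), THF, −78 °C; then dimethyl(methylidene)ammonium iodide (3 equiv), −78 → 0 °C
Reagents that add atoms: Eschenmoser's salt, C=[N+](C)C.[I-]
Why: Mannich reaction of the lactone lithium enolate (C15 is the only enolisable position) with the iminium salt, expected to add anti to C14; the new C15 centre is of no consequence because it is destroyed in step 17.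

Step 17
Reactants: 24 Mannich base
Product: 26 (3aR,6E,8S,10E,12S,14E,15aS)-12-(tert-butyldimethylsilyloxy)-6,10,14-trimethyl-3-methylidene-8-(triethylsilyloxy)-3a,4,5,8,9,12,13,15a-octahydrocyclotetradeca[b]furan-2(3H)-one, via ammonium iodide 25 (not isolated)
Conditions: MeI (excess), MeOH/CH2Cl2, rt; concentrate; then aq NaHCO3, CH2Cl2, rt
Reagents that add atoms: none
Why: N-Methylation followed by Hofmann-type (E1cB) elimination of trimethylamine from the β-ammonio lactone gives the C15=C17 exo-methylene under mild bicarbonate conditions that leave both silyl ethers intact.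

Step 18
Reactants: 26 bis-silyl α-methylene lactone
Product: 27 (3aR,6E,8S,10E,12S,14E,15aS)-12-(tert-butyldimethylsilyloxy)-8-hydroxy-6,10,14-trimethyl-3-methylidene-3a,4,5,8,9,12,13,15a-octahydrocyclotetradeca[b]furan-2(3H)-one
Conditions: PPTS (0.2 equiv), MeOH/CH2Cl2 (1:1), 0 °C
Reagents that add atoms: none
Why: Acid-catalysed methanolysis cleaves the secondary TES ether much faster than the secondary TBS ether, so only the C10 hydroxyl should be freed, and weak acid does not promote conjugate addition of methanol to the α-methylene lactone.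

Step 19
Reactants: 27 C10 alcohol
Product: 28 (3aR,6E,8S,10E,12S,14E,15aS)-12-(tert-butyldimethylsilyloxy)-6,10,14-trimethyl-3-methylidene-2-oxo-2,3,3a,4,5,8,9,12,13,15a-decahydrocyclotetradeca[b]furan-8-yl acetate
Conditions: Ac2O, pyridine, DMAP (cat.), CH2Cl2, 0 °C → rt
Reagents that add atoms: acetic anhydride, CC(=O)OC(C)=O
Why: DMAP-catalysed acylation of the only free hydroxyl installs the C10 acetate with retention at C10.

Step 20
Reactants: 28 C10 acetate
Product: 29 (3aR,6E,8S,10E,12S,14E,15aS)-12-hydroxy-6,10,14-trimethyl-3-methylidene-2-oxo-2,3,3a,4,5,8,9,12,13,15a-decahydrocyclotetradeca[b]furan-8-yl acetate (CNP0406430.1)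
Conditions: HF·pyridine, pyridine, THF, 0 °C → rt
Reagents that add atoms: none
Why: Buffered fluoride desilylation removes the C6 TBS group under mildly acidic conditions that should not cleave or migrate the allylic acetate or add to the α-methylene lactone.

**Compound list**

1 | but-2-yn-1-ol | CC#CCO | starting material
2 | (E)-alkenylzirconocene: C3- and O-zirconated adduct of 1 with Cp2ZrCl on C3 (cis to H2) and on oxygen (Cp drawn η1) | C/C(=C\CO[Zr](Cl)(C1C=CC=C1)C1C=CC=C1)[Zr](Cl)(C1C=CC=C1)C1C=CC=C1 | intermediate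
3 | (E)-3-iodobut-2-en-1-ol | C/C(I)=C\CO | intermediate
4 | (E)-3-iodobut-2-enal | C/C(I)=C\C=O | intermediate
5 | methyl 3-methylbut-2-enoate | COC(=O)C=C(C)C | starting material
6 | tert-butyl{[(1Z)-1-methoxy-3-methylbuta-1,3-dien-1-yl]oxy}dimethylsilane | C=C(C)/C=C(OC)\O[Si](C)(C)C(C)(C)C | intermediate
7 | methyl (2E,5S,6E)-5-hydroxy-7-iodo-3-methylocta-2,6-dienoate | COC(=O)/C=C(\C)C[C@H](O)/C=C(\C)I | intermediate
8 | methyl (2E,5S,6E)-7-iodo-3-methyl-5-(triethylsilyloxy)octa-2,6-dienoate | COC(=O)/C=C(\C)C[C@H](O[Si](CC)(CC)CC)/C=C(\C)I | intermediate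
9 | (2E,5S,6E)-7-iodo-3-methyl-5-(triethylsilyloxy)octa-2,6-dien-1-ol | OC/C=C(\C)C[C@H](O[Si](CC)(CC)CC)/C=C(\C)I | intermediate
10 | (2E,5S,6E)-7-iodo-3-methyl-5-(triethylsilyloxy)octa-2,6-dienal | O=C/C=C(\C)C[C@H](O[Si](CC)(CC)CC)/C=C(\C)I | intermediate
11 | methyl (2E,5S,6E,9S,10E)-5-hydroxy-11-iodo-3,7-dimethyl-9-(triethylsilyloxy)dodeca-2,6,10-trienoate | COC(=O)/C=C(\C)C[C@H](O)/C=C(\C)C[C@H](O[Si](CC)(CC)CC)/C=C(\C)I | intermediate
12 | methyl (2E,5S,6E,9S,10E)-5-(tert-butyldimethylsilyloxy)-11-iodo-3,7-dimethyl-9-(triethylsilyloxy)dodeca-2,6,10-trienoate | COC(=O)/C=C(\C)C[C@H](O[Si](C)(C)C(C)(C)C)/C=C(\C)C[C@H](O[Si](CC)(CC)CC)/C=C(\C)I | intermediate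
13 | (2E,5S,6E,9S,10E)-5-(tert-butyldimethylsilyloxy)-11-iodo-3,7-dimethyl-9-(triethylsilyloxy)dodeca-2,6,10-trien-1-ol | OC/C=C(\C)C[C@H](O[Si](C)(C)C(C)(C)C)/C=C(\C)C[C@H](O[Si](CC)(CC)CC)/C=C(\C)I | intermediate
14 | (2E,5S,6E,9S,10E)-5-(tert-butyldimethylsilyloxy)-11-iodo-3,7-dimethyl-9-(triethylsilyloxy)dodeca-2,6,10-trienal | O=C/C=C(\C)C[C@H](O[Si](C)(C)C(C)(C)C)/C=C(\C)C[C@H](O[Si](CC)(CC)CC)/C=C(\C)I | intermediate
15 | ethyl propiolate | C#CC(=O)OCC | starting material
16 | ethyl (4S,5E,8S,9E,12S,13E)-8-(tert-butyldimethylsilyloxy)-4-hydroxy-14-iodo-6,10-dimethyl-12-(triethylsilyloxy)pentadeca-5,9,13-trien-2-ynoate | CCOC(=O)C#C[C@@H](O)/C=C(\C)C[C@H](O[Si](C)(C)C(C)(C)C)/C=C(\C)C[C@H](O[Si](CC)(CC)CC)/C=C(\C)I | intermediate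
17 | ethyl (2Z,4R,5E,8S,9E,12S,13E)-8-(tert-butyldimethylsilyloxy)-4-hydroxy-14-iodo-6,10-dimethyl-12-(triethylsilyloxy)pentadeca-2,5,9,13-tetraenoate | CCOC(=O)/C=C\[C@@H](O)/C=C(\C)C[C@H](O[Si](C)(C)C(C)(C)C)/C=C(\C)C[C@H](O[Si](CC)(CC)CC)/C=C(\C)I | intermediate
18 | (5R)-5-[(1E,4S,5E,8S,9E)-4-(tert-butyldimethylsilyloxy)-10-iodo-2,6-dimethyl-8-(triethylsilyloxy)undeca-1,5,9-trien-1-yl]furan-2(5H)-one | O=C1C=C[C@@H](O1)/C=C(\C)C[C@H](O[Si](C)(C)C(C)(C)C)/C=C(\C)C[C@H](O[Si](CC)(CC)CC)/C=C(\C)I | intermediate
19 | vinylmagnesium bromide | C=C[Mg]Br | starting material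
20 | O-trimethylsilyl ketene acetal of 21 (4,5-trans-2-trimethylsilyloxy-4-vinyl-4,5-dihydrofuran) | C=C[C@@H]1C=C(O[Si](C)(C)C)O[C@H]1/C=C(\C)C[C@H](O[Si](C)(C)C(C)(C)C)/C=C(\C)C[C@H](O[Si](CC)(CC)CC)/C=C(\C)I | intermediate
21 | (4S,5R)-5-[(1E,4S,5E,8S,9E)-4-(tert-butyldimethylsilyloxy)-10-iodo-2,6-dimethyl-8-(triethylsilyloxy)undeca-1,5,9-trien-1-yl]-4-vinyldihydrofuran-2(3H)-one (key-step precursor) | C=C[C@@H]1CC(=O)O[C@H]1/C=C(\C)C[C@H](O[Si](C)(C)C(C)(C)C)/C=C(\C)C[C@H](O[Si](CC)(CC)CC)/C=C(\C)I | intermediate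
22 | B-alkyl-9-BBN borane: 4-[2-(9-borabicyclo[3.3.1]nonan-9-yl)ethyl] analogue of 21 (boron on C13; stereocentres unchanged) | B1(C2CCCC1CCC2)CC[C@@H]1CC(=O)O[C@H]1/C=C(\C)C[C@H](O[Si](C)(C)C(C)(C)C)/C=C(\C)C[C@H](O[Si](CC)(CC)CC)/C=C(\C)I | intermediate
23 | (3aR,6E,8S,10E,12S,14E,15aR)-12-(tert-butyldimethylsilyloxy)-6,10,14-trimethyl-8-(triethylsilyloxy)-3a,4,5,8,9,12,13,15a-octahydrocyclotetradeca[b]furan-2(3H)-one (key-step product; trans-fused) | C1C(=O)O[C@H]2/C=C(\C)C[C@H](O[Si](C)(C)C(C)(C)C)/C=C(\C)C[C@H](O[Si](CC)(CC)CC)/C=C(\C)CC[C@H]12 | intermediate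
24 | (3S,3aR,6E,8S,10E,12S,14E,15aR)-3-[(dimethylamino)methyl]-12-(tert-butyldimethylsilyloxy)-6,10,14-trimethyl-8-(triethylsilyloxy)-3a,4,5,8,9,12,13,15a-octahydrocyclotetradeca[b]furan-2(3H)-one (expected C15 epimer) | CN(C)C[C@H]1C(=O)O[C@H]2/C=C(\C)C[C@H](O[Si](C)(C)C(C)(C)C)/C=C(\C)C[C@H](O[Si](CC)(CC)CC)/C=C(\C)CC[C@H]12 | intermediate
25 | trimethylammonium iodide of 24 | C[N+](C)(C)C[C@H]1C(=O)O[C@H]2/C=C(\C)C[C@H](O[Si](C)(C)C(C)(C)C)/C=C(\C)C[C@H](O[Si](CC)(CC)CC)/C=C(\C)CC[C@H]12.[I-] | intermediate
26 | (3aR,6E,8S,10E,12S,14E,15aS)-12-(tert-butyldimethylsilyloxy)-6,10,14-trimethyl-3-methylidene-8-(triethylsilyloxy)-3a,4,5,8,9,12,13,15a-octahydrocyclotetradeca[b]furan-2(3H)-one | C=C1C(=O)O[C@H]2/C=C(\C)C[C@H](O[Si](C)(C)C(C)(C)C)/C=C(\C)C[C@H](O[Si](CC)(CC)CC)/C=C(\C)CC[C@H]12 | intermediate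
27 | (3aR,6E,8S,10E,12S,14E,15aS)-12-(tert-butyldimethylsilyloxy)-8-hydroxy-6,10,14-trimethyl-3-methylidene-3a,4,5,8,9,12,13,15a-octahydrocyclotetradeca[b]furan-2(3H)-one | C=C1C(=O)O[C@H]2/C=C(\C)C[C@H](O[Si](C)(C)C(C)(C)C)/C=C(\C)C[C@H](O)/C=C(\C)CC[C@H]12 | intermediate
28 | (3aR,6E,8S,10E,12S,14E,15aS)-12-(tert-butyldimethylsilyloxy)-6,10,14-trimethyl-3-methylidene-2-oxo-2,3,3a,4,5,8,9,12,13,15a-decahydrocyclotetradeca[b]furan-8-yl acetate | C=C1C(=O)O[C@H]2/C=C(\C)C[C@H](O[Si](C)(C)C(C)(C)C)/C=C(\C)C[C@H](OC(C)=O)/C=C(\C)CC[C@H]12 | intermediate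
29 | (3aR,6E,8S,10E,12S,14E,15aS)-12-hydroxy-6,10,14-trimethyl-3-methylidene-2-oxo-2,3,3a,4,5,8,9,12,13,15a-decahydrocyclotetradeca[b]furan-8-yl acetate (CNP0406430.1; cembrane numbering 1R,2S,6S,10S) | C=C1C(=O)O[C@H]2/C=C(\C)C[C@H](O)/C=C(\C)C[C@H](OC(C)=O)/C=C(\C)CC[C@H]12 | target

**Summary**

Total step count: 20.
Longest linear sequence: 19 steps (1 to 29 through steps 1, 2 and 4–20); step 3 is a one-step branch whose product 6 is used in steps 4 and 8.

**Three steps most likely to fail**

Step 15 (macrocyclisation). Intermolecular coupling may outrun ring closure and give dimers and oligomers; the alkylborane may be lost by protodeboronation or, after transmetalation, by β-hydride elimination; and the aqueous base may open the lactone. The fallback keeps the C12–C13 bond but replaces the alkylborane by an alkylzinc reagent under base-free conditions. From 21, hydroboration–oxidation (9-BBN; then NaBO3·4H2O) should give the primary C13 alcohol F1, and iodination (I2, PPh3, imidazole) the primary C13 iodide F2. Zinc insertion (Zn–Cu couple, benzene/DMA), which takes place at the C(sp3)–I bond and not at the alkenyl iodide, should give the alkylzinc iodide F3. Slow addition of F3 to Pd2(dba)3/tri(2-furyl)phosphine in THF/NMP (intramolecular Negishi coupling at high dilution) returns to the route at 23.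

Step 13 (semihydrogenation–lactonisation). Hydrogenolysis of the C12–I bond, or poisoning of the catalyst by the iodide before the ynoate is consumed, may stop the reduction or erode the iodide. The fallback builds the butenolide by ring-closing metathesis, without hydrogen or palladium. From 14, enantioselective vinylation (divinylzinc with a chiral amino alcohol ligand such as DAIB, toluene, antipode chosen for Re-face addition) should give the divinyl carbinol F4, and acryloyl chloride/Et3N/DMAP the acrylate F5. Grubbs second-generation catalyst (CH2Cl2, 40 °C) should close the five-membered ring between the acrylate and the vinyl group with loss of ethene, the trisubstituted alkenes and the iodoalkene being too hindered to take part. This returns to the route at 18 and replaces steps 12 and 13.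

Step 14 (vinyl cuprate addition). Copper–iodine exchange or cross-coupling at the C12–I bond, or SN2′ displacement of the allylic lactone oxygen, may compete with 1,4-addition. The fallback replaces magnesium/copper by boron/rhodium: rhodium(I)-catalysed conjugate addition of potassium vinyltrifluoroborate to 18 ([Rh(cod)OH]2, dioxane/H2O, 50–80 °C). This carbometalation does not exchange with alkenyl iodides and is again directed anti to the C2 substituent by the ring. It leads from 18 directly to 21 and makes no new compound (F0).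

**Further compounds**

F1 | step 15 | 4-(2-hydroxyethyl) analogue of 21 (C13 primary alcohol; 4,5-trans) | OCC[C@@H]1CC(=O)O[C@H]1/C=C(\C)C[C@H](O[Si](C)(C)C(C)(C)C)/C=C(\C)C[C@H](O[Si](CC)(CC)CC)/C=C(\C)I
F2 | step 15 | 4-(2-iodoethyl) analogue of 21 (C13 primary iodide; 4,5-trans) | ICC[C@@H]1CC(=O)O[C@H]1/C=C(\C)C[C@H](O[Si](C)(C)C(C)(C)C)/C=C(\C)C[C@H](O[Si](CC)(CC)CC)/C=C(\C)I
F3 | step 15 | C13 alkylzinc iodide derived from F2 | I[Zn]CC[C@@H]1CC(=O)O[C@H]1/C=C(\C)C[C@H](O[Si](C)(C)C(C)(C)C)/C=C(\C)C[C@H](O[Si](CC)(CC)CC)/C=C(\C)I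
F4 | step 13 | (3R,4E,7S,8E,11S,12E)-7-(tert-butyldimethylsilyloxy)-13-iodo-5,9-dimethyl-11-(triethylsilyloxy)tetradeca-1,4,8,12-tetraen-3-ol | C=C[C@@H](O)/C=C(\C)C[C@H](O[Si](C)(C)C(C)(C)C)/C=C(\C)C[C@H](O[Si](CC)(CC)CC)/C=C(\C)I
F5 | step 13 | (3R,4E,7S,8E,11S,12E)-7-(tert-butyldimethylsilyloxy)-13-iodo-5,9-dimethyl-11-(triethylsilyloxy)tetradeca-1,4,8,12-tetraen-3-yl prop-2-enoate | C=CC(=O)O[C@H](C=C)/C=C(\C)C[C@H](O[Si](C)(C)C(C)(C)C)/C=C(\C)C[C@H](O[Si](CC)(CC)CC)/C=C(\C)I
F0 | step 14 | none | none
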